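Numbering is that of labdane: ring A = C1–C5 and C10, ring B = C5–C10, chain C11–C16, C17 on C8, C18/C19 on C4, C20 on C10.
Cuts, in retrosynthetic order: C6–O and C8–O (back, through a 7,8-epoxy-6-ketone and a 7-en-6-one, to a C7=C8 alkene); then C4–C5 and C9–C10, which opens both rings to an acyclic all-E tetraenoate; last C13=C14, which leaves a C18 methyl ketone and a phosphonoacetate.
Forward: the chain is completed at C13=C14, ring A and then ring B close in one proton-initiated cascade, and ring B is oxidised afterwards at C6 and C8.
Enabling feature: rings A and B are the chair–chair folded form of the C3=C4, C5=C10 and C8=C9 alkenes of an all-E polyene; the remaining alkene, C13=C14, is conjugated to the C15 ester and too electron-poor to add to a cation, so a cascade started at C3 has to end at C8 after two rings.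
Stereochemistry: C5, C9 and C10 come from the chiral acid (absolute sense) and the E-alkene chair–chair fold (relative); C8 from epoxidation anti to C20; C6 from an electron-transfer reduction that delivers the equatorial alcohol.

Key step: step 2

Assumption: (5E,9E)-farnesylacetone is available as the single geometric isomer, and the (S)-configured acid is taken to favour the fold that leads to 10R, the (R)-acid being used in the same way if the sense proves opposite.

Step 1
Reactants: 1 (5E,9E)-farnesylacetone; 2 trimethyl phosphonoacetate
Product: 3 methyl (2E,6E,10E)-geranylgeranoate
Conditions: NaH, THF, 0 °C → rt; chromatography (AgNO3–silica) to remove the 2Z isomer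
Reagents that add atoms: none
Why: Horner–Wadsworth–Emmons olefination of the methyl ketone with the sodium salt of the stabilised phosphonate, in which reversible addition favours the oxaphosphetane that places the ester trans to the long chain, so the 2E enoate should predominate and the minor 2Z isomer is separable, while the 5E and 9E alkenes are untouched.

Step 2
Reactants: 3 methyl (2E,6E,10E)-geranylgeranoate
Product: 4 methyl ent-labda-7,13E-dien-15-oate (5R,9R,10R; trans-fused, H5 and H9 anti to C20)
Conditions: (S)-2'-(2-fluorobenzyloxy)-1,1'-binaphthalen-2-ol (2 equiv), SnCl4 (2 equiv), toluene, −78 °C, then −45 °C; Et3N, then aq NaHCO3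
Reagents that add atoms: none
Why: Proposed new method: the binaphthol O–H, acidified by coordination of its oxygen to SnCl4 and held in a chiral pocket, protonates C3 of the terminal C3=C4 alkene (the ester carbonyl also binds tin, hence two equivalents of acid), and the C4 cation is captured at once by the pre-folded chain, so that C4–C5 and then C9–C10 form and the C8 cation is discharged by loss of the axial H7. The closest known reaction type is the enantioselective cyclization of polyprenoids bearing aryl or hydroxyl terminators with this class of Lewis-acid-assisted chiral Brønsted acids, together with the racemic superacid cyclization of geranylgeranoates to bicyclic 7-ene esters; the new element is the pairing of the chiral acid with a cascade that ends by proton loss. Ring A closes 6-endo-trig (C4 onto C5 of the C5=C10 alkene) and ring B closes 6-endo-trig (C10 onto C9 of the C8=C9 alkene), each through a chair. C5 and C10 are set by anti addition across the E C5=C10 alkene (trans ring fusion) and C9 by anti addition across the E C8=C9 alkene (H9 anti to C20, side chain equatorial), while the absolute sense follows from which of the two enantiomeric chair–chair folds fits the (S)-acid at the moment of protonation. The step needs initiation at the terminal alkene only, a stop after two rings and proton loss from C7: the first is secured by the unhindered trisubstituted isopropylidene end, the second by the electron-poor enoate, and the third by the alignment of axial H7 with the empty orbital at C8 and by the reversibility of proton loss toward C17 under the acid at −45 °C.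

Step 3
Reactants: 4 methyl ent-labda-7,13E-dien-15-oate
Product: 5 methyl ent-6-oxolabda-7,13E-dien-15-oate
Conditions: CrO3, 3,5-dimethylpyrazole, CH2Cl2, −20 °C
Reagents that add atoms: chromium trioxide, O=[Cr](=O)=O
Why: Allylic oxidation with the CrO3–3,5-dimethylpyrazole complex (hexavalent chromium) takes C6, the only allylic methylene of the electron-rich ring alkene, to the ketone and leaves the alkene in place, while C12 and C16 next to the electron-poor enoate and the hindered tertiary C9–H react more slowly, and no stereocentre is formed (C5 stays in its preferred trans-fused configuration).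

Step 4
Reactants: 5 methyl ent-6-oxolabda-7,13E-dien-15-oate
Product: 6 methyl ent-7α,8α-epoxy-6-oxolabd-13E-en-15-oate (epoxide oxygen anti to C20)
Conditions: 30% H2O2, NaOH (0.3 equiv), MeOH, 0 °C → rt
Reagents that add atoms: hydrogen peroxide, OO
Why: Weitz–Scheffer nucleophilic epoxidation, in which hydroperoxide adds only to C8 of the enone (the enoate ester is far less electrophilic) from the face opposite the axial C20 methyl, which blocks the other trajectory by a 1,3-diaxial contact, and the enolate closes on the same face, so that C8 carries oxygen anti to C20 with C17 axial and C7 follows from the cis ring closure.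

Step 5
Reactants: 6 methyl ent-7α,8α-epoxy-6-oxolabd-13E-en-15-oate
Product: 7 methyl ent-8α-hydroxy-6-oxolabd-13E-en-15-oate (8-OH anti to C20, C17 axial)
Conditions: SmI2 (2.2 equiv), THF/MeOH, −90 °C
Reagents that add atoms: none
Why: Reductive opening of an α,β-epoxy ketone with SmI2 (divalent samarium), in which two single-electron transfers to the ketone break the C7–O bond α to the carbonyl and methanol protonates the samarium enolate, so that the C8–O bond and its configuration are untouched, the low temperature suppresses β-elimination of the tertiary hydroxyl and the isolated enoate is not reduced.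

Step 6
Reactants: 7 methyl ent-8α-hydroxy-6-oxolabd-13E-en-15-oate
Product: 8 methyl ent-6α,8α-dihydroxylabd-13E-en-15-oate (CNP0289884.1; both hydroxyls equatorial and anti to C20)
Conditions: SmI2 (3 equiv), THF/MeOH, 0 °C
Reagents that add atoms: none
Why: Hydroxyl-assisted single-electron (ketyl) reduction of a β-hydroxy ketone with SmI2, in which the samarium ketyl held near the 8-hydroxyl keeps its bulky O–Sm group equatorial and C6 is protonated in the axial position, giving the equatorial alcohol anti to C20, which is the epimer that dissolving-metal reductions give for ketones flanked by syn-axial methyl groups and the opposite of what hydride reagents (able to approach only anti to C17, C19 and C20) would deliver, while SmI2 without strongly donating additives should leave the β,β-disubstituted enoate alone.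

Compound list
1 | (5E,9E)-farnesylacetone [(5E,9E)-6,10,14-trimethylpentadeca-5,9,13-trien-2-one] | CC(=O)CC/C=C(\C)CC/C=C(\C)CCC=C(C)C | starting material
2 | trimethyl phosphonoacetate | COC(=O)CP(=O)(OC)OC | starting material
3 | methyl (2E,6E,10E)-geranylgeranoate [methyl (2E,6E,10E)-3,7,11,15-tetramethylhexadeca-2,6,10,14-tetraenoate] | COC(=O)/C=C(\C)CC/C=C(\C)CC/C=C(\C)CCC=C(C)C | intermediate
4 | methyl ent-labda-7,13E-dien-15-oate (5R,9R,10R) | COC(=O)/C=C(\C)CC[C@H]1[C@]2(C)CCCC(C)(C)[C@H]2CC=C1C | intermediate
5 | methyl ent-6-oxolabda-7,13E-dien-15-oate (5R,9R,10S) | COC(=O)/C=C(\C)CC[C@H]1[C@]2(C)CCCC(C)(C)[C@H]2C(=O)C=C1C | intermediate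
6 | methyl ent-7α,8α-epoxy-6-oxolabd-13E-en-15-oate (5R,7R,8R,9S,10S; epoxide anti to C20) | COC(=O)/C=C(\C)CC[C@H]1[C@]2(C)CCCC(C)(C)[C@H]2C(=O)[C@@H]3O[C@]13C | intermediate
7 | methyl ent-8α-hydroxy-6-oxolabd-13E-en-15-oate (5R,8S,9S,10S) | COC(=O)/C=C(\C)CC[C@H]1[C@]2(C)CCCC(C)(C)[C@H]2C(=O)C[C@]1(C)O | intermediate
8 | methyl ent-6α,8α-dihydroxylabd-13E-en-15-oate (5R,6R,8S,9S,10R), CNP0289884.1 | COC(=O)/C=C(\C)CC[C@H]1[C@]2(C)CCCC(C)(C)[C@H]2[C@H](O)C[C@]1(C)O | target

Total step count: 6
Longest linear sequence: 6 steps (1 to 8)

Steps most likely to fail

Step 2. The cascade may stop after ring A has closed, the C8 cation may lose a proton toward C17 or C9 instead of C7, the acid may discriminate poorly between the two enantiomeric folds, and the ester may sequester SnCl4. Fallback with known chemistry: setting out from 3, cyclization with fluorosulfonic acid (FSO3H) in 2-nitropropane at −78 °C is used. This is the racemic superacid protocol established for geranylgeranoates, in which alkene isomers are returned to the C8 cation before the quench. It would give 4 as a racemate with its antipode, methyl (5S,9S,10S)-labda-7,13E-dien-15-oate F1. The two would be separated by preparative chromatography on a cellulose tris(3,5-dimethylphenylcarbamate) phase, and the route is rejoined at 4.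

Step 6. C6 may be protonated from the open face (giving the axial alcohol), electron transfer to the hindered ketone may be too slow without additives, and stronger activation would start conjugate reduction of the enoate. Fallback, which delivers oxygen rather than hydrogen to C6 and sets out from epoxy ketone 6, bypassing 7: Wharton transposition (N2H4·H2O, AcOH, MeOH) would give methyl ent-8α-hydroxylabda-6,13E-dien-15-oate F2, with the C8–O bond of the epoxide retained. Suprafacial 1,3-transposition of this tertiary allylic alcohol with O3ReOSiPh3 (cat.) in Et2O, driven by relief of the C17/C20 diaxial contact, would move the oxygen to the face of C6 anti to C20 and give methyl ent-6α-hydroxylabda-7,13E-dien-15-oate F3. Mukaiyama hydration (Co(acac)2, PhSiH3, O2, i-PrOH) would then add hydrogen to C7 and trap the tertiary C8 radical with oxygen anti to C20, and the route is rejoined at the target 8.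

Step 4. Hydroperoxide may add too slowly to the hindered, fully substituted C8, some attack may occur syn to C20, and prolonged base may saponify the methyl ester. Fallback setting out from enone 5 and bypassing 6: conjugate borylation (CuCl, NaOt-Bu, bis[2-(diphenylphosphino)phenyl] ether, B2pin2, MeOH, THF) would place boron on C8 from the face anti to C20. It would give methyl ent-6-oxo-8α-(4,4,5,5-tetramethyl-1,3,2-dioxaborolan-2-yl)labd-13E-en-15-oate F4. Oxidation with NaBO3·4H2O in THF/H2O, which proceeds with retention at carbon, would give hydroxy ketone 7, where the route is rejoined.

Further compounds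
F1 | step 2 | methyl (5S,9S,10S)-labda-7,13E-dien-15-oate (antipode of 4) | COC(=O)/C=C(\C)CC[C@@H]1[C@@]2(C)CCCC(C)(C)[C@@H]2CC=C1C
F2 | step 6 | methyl ent-8α-hydroxylabda-6,13E-dien-15-oate | COC(=O)/C=C(\C)CC[C@H]1[C@]2(C)CCCC(C)(C)[C@H]2C=C[C@]1(C)O
F3 | step 6 | methyl ent-6α-hydroxylabda-7,13E-dien-15-oate | COC(=O)/C=C(\C)CC[C@H]1[C@]2(C)CCCC(C)(C)[C@H]2[C@H](O)C=C1C
F4 | step 4 | methyl ent-6-oxo-8α-(4,4,5,5-tetramethyl-1,3,2-dioxaborolan-2-yl)labd-13E-en-15-oate | COC(=O)/C=C(\C)CC[C@H]1[C@]2(C)CCCC(C)(C)[C@H]2C(=O)C[C@]1(C)B3OC(C)(C)C(C)(C)O3
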